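**Retrosynthetic overview**

1. Target 20 ⇐ α-tocopherol 18 by oxidative opening of the pyran ring. The enabling feature is that the C3′ hydroxyl oxygen lies five atoms from quinone carbon C1 (O–C3′–C2′–C1′–C2–C1), so it can be tied to C1 as a six-membered cyclic enol ether; in that ring the oxygen is the donor of a 2-alkoxydiene (quinone atoms C5=C6–C1(O)=C2).
2. 18 ⇐ 6-formylchroman 16 (Dakin oxidation) ⇐ dienyl ether 12 + but-2-ynal 14: a Diels–Alder reaction with in-flask dehydrogenation forms C2–C3 and C4–C5 of the quinone ring (C4a–C5 and C6–C7 of the chromene) and with them the whole hexasubstituted carbocycle.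
3. 12 ⇐ ketene acetal phosphate 10 + (Z)-but-2-en-2-ylboronic acid 11 (Suzuki–Miyaura coupling) ⇐ δ-lactone 8.
4. 8 ⇐ (3R)-1,3-diol 3 by two-carbon homologation and lactonisation ⇐ natural (E)-phytol 1 by Sharpless epoxidation and hydride opening (C3′ set by the catalyst, C7′ and C11′ taken from phytol).
5. Ring order: pyran ring first (lactone 8, step 4), carbocycle second (step 8), pyran ring opened last (step 10).

Key step: step 8

Remark: natural phytol is taken as the geometrically pure (2E,7R,11R) isomer; chromene numbering (O1, C2 … C8a) is used for the bicyclic intermediates, and quinone numbering (C1 … C6, side chain C1′ …) for the target.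

**Step 1**
Reactants: 1 (2E,7R,11R)-3,7,11,15-tetramethylhexadec-2-en-1-ol (natural phytol)
Product: 2 [(2R,3R)-3-methyl-3-[(4R,8R)-4,8,12-trimethyltridecyl]oxiran-2-yl]methanol
Conditions: Ti(OiPr)4 (10 mol%), D-(−)-diethyl tartrate (12 mol%), t-BuOOH (2 equiv), powdered 4 Å molecular sieves, CH2Cl2, −20 °C
Reagents that add atoms: tert-butyl hydroperoxide CC(C)(C)OO
Why: Sharpless asymmetric epoxidation of an (E)-trisubstituted allylic alcohol; the titanium–D-(−)-tartrate catalyst delivers oxygen to the face that gives the (2R,3R)-epoxide (L-(+)-tartrate gives the (2S,3S) series with E-allylic alcohols of this type), which fixes the later carbinol carbon C3′ as R.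

**Step 2**
Reactants: 2 [(2R,3R)-3-methyl-3-[(4R,8R)-4,8,12-trimethyltridecyl]oxiran-2-yl]methanol
Product: 3 (3R,7R,11R)-3,7,11,15-tetramethylhexadecane-1,3-diol
Conditions: NaAlH2(OCH2CH2OMe)2, THF, 0 °C to rt; aq. NaOH work-up
Reagents that add atoms: none
Why: Regioselective reductive opening of a 2,3-epoxy alcohol, in which the alkoxide-bound aluminium hydride delivers hydride intramolecularly to C2 (also the less substituted carbon), so the C3–O bond is not broken and C3 stays R.

**Step 3**
Reactants: 3 (3R,7R,11R)-3,7,11,15-tetramethylhexadecane-1,3-diol; 4 ethyl (triphenylphosphoranylidene)acetate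
Product: 6 ethyl (2E,5R,9R,13R)-5-hydroxy-5,9,13,17-tetramethyloctadec-2-enoate, via hydroxy aldehyde 5 (not isolated)
Conditions: TEMPO (10 mol%), PhI(OAc)2 (1.1 equiv), CH2Cl2, rt; then 4 (1.3 equiv), rt
Reagents that add atoms: none
Why: TEMPO/PhI(OAc)2 oxidises only the primary alcohol (the tertiary one has no carbinol hydrogen), and the stabilised ylide added to the same flask traps the elimination-prone β-hydroxy aldehyde in an E-selective Wittig olefination.

**Step 4**
Reactants: 6 ethyl (2E,5R,9R,13R)-5-hydroxy-5,9,13,17-tetramethyloctadec-2-enoate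
Product: 8 (6R)-6-methyl-6-[(4R,8R)-4,8,12-trimethyltridecyl]oxan-2-one, via saturated hydroxy ester 7 (not isolated)
Conditions: H2 (1 atm), Pd/C, EtOAc, rt; filter; then camphorsulfonic acid (5 mol%), toluene, 60 °C, EtOH distilled off
Reagents that add atoms: none
Why: Heterogeneous hydrogenation of the conjugated alkene followed by acid-catalysed lactonisation (intramolecular transesterification) of the gem-disubstituted δ-hydroxy ester, which closes the six-membered ring by acyl–oxygen cleavage and so breaks no bond to the quaternary stereocentre.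

**Step 5**
Reactants: 8 (6R)-6-methyl-6-[(4R,8R)-4,8,12-trimethyltridecyl]oxan-2-one
Product: 10 (2R)-2-methyl-2-[(4R,8R)-4,8,12-trimethyltridecyl]-3,4-dihydro-2H-pyran-6-yl diphenyl phosphate, via potassium enolate 9 (not isolated)
Conditions: KN(SiMe3)2 (1.3 equiv) added to 8 and (PhO)2P(O)Cl (1.5 equiv), HMPA, THF, −78 °C; Et3N-buffered work-up
Reagents that add atoms: diphenyl chlorophosphate O=P(Cl)(Oc1ccccc1)Oc1ccccc1
Why: Enol phosphate formation: kinetic deprotonation of the lactone with the electrophile already present and O-phosphorylation of the enolate give the cyclic ketene acetal phosphate, a stable electrophile for cross-coupling.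

**Step 6**
Reactants: 10 (2R)-2-methyl-2-[(4R,8R)-4,8,12-trimethyltridecyl]-3,4-dihydro-2H-pyran-6-yl diphenyl phosphate; 11 (Z)-but-2-en-2-ylboronic acid
Product: 12 (2R)-6-[(2E)-but-2-en-2-yl]-2-methyl-2-[(4R,8R)-4,8,12-trimethyltridecyl]-3,4-dihydro-2H-pyran
Conditions: Pd(PPh3)4 (5 mol%), aq. Na2CO3, 1,2-dimethoxyethane, 60 °C; chromatography on Et3N-deactivated silica
Reagents that add atoms: none
Why: Suzuki–Miyaura coupling of a lactone-derived ketene acetal phosphate with an alkenylboronic acid, which proceeds with retention of alkene geometry (Z in 11 and E in 12 differ only by substituent priority) and installs the 2-alkoxy-1,3-diene.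

**Step 7**
Reactants: 13 but-2-yn-1-ol
Product: 14 but-2-ynal
Conditions: activated MnO2 (10 equiv), CH2Cl2, rt; filter; solvent exchanged to toluene and used as a solution
Reagents that add atoms: none
Why: Activated MnO2 oxidises propargylic alcohols selectively to ynals without over-oxidation.

**Step 8**
Reactants: 12 (2R)-6-[(2E)-but-2-en-2-yl]-2-methyl-2-[(4R,8R)-4,8,12-trimethyltridecyl]-3,4-dihydro-2H-pyran; 14 but-2-ynal
Product: 16 (2R)-2,5,7,8-tetramethyl-2-[(4R,8R)-4,8,12-trimethyltridecyl]-3,4-dihydro-2H-chromene-6-carbaldehyde, via tetrahydrochromene cycloadduct 15 (not isolated)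
Conditions: 14 (2 equiv), 2,6-di-tert-butyl-4-methylphenol (1 mol%), toluene, 90 °C, sealed tube; cool; then DDQ (1.1 equiv), 0 °C to rt
Reagents that add atoms: none
Why: The 2-alkoxy-1,3-diene of 12 (the pyran enol ether C5=C6 conjugated with the E-butenyl group) adds suprafacially to the C≡C bond of the ynal in a concerted, asynchronous normal-demand Diels–Alder reaction, and DDQ then removes a doubly allylic hydride and a proton from C4a and C7 of 15 to give the arene. The closest known reaction type is the cycloaddition of 2-alkoxy- and 2-silyloxy-1,3-dienes with acetylenic aldehydes and ketones followed by dehydrogenation of the cyclohexa-1,4-diene. The carbocycle is closed in an intermolecular [4+2] mode by the bonds C4a–C5 and C6–C7, which become C2–C3 and C4–C5 of the quinone. The two sp3 centres created (C4a and C7) are erased on aromatisation, so no stereocontrol is needed, and C2 is remote and untouched. The selectivity required is regiochemical (formyl at C6, para to the ring oxygen); it is secured by the enol-ether oxygen, which makes pyran C5 the most nucleophilic diene terminus and sends it to the β-carbon of the ynal, reinforced by the methyl group on the other terminus. Both terminal substituents point outward in the s-cis diene (E-butenyl group, ring-held enol ether), and uncatalysed conditions keep the enol ether from adding to the formyl group.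

**Step 9**
Reactants: 16 (2R)-2,5,7,8-tetramethyl-2-[(4R,8R)-4,8,12-trimethyltridecyl]-3,4-dihydro-2H-chromene-6-carbaldehyde
Product: 18 (2R,4′R,8′R)-α-tocopherol, via tocopheryl formate 17 (not isolated)
Conditions: m-CPBA (1.3 equiv), NaHCO3, CH2Cl2, 0 °C to rt; then K2CO3 (0.2 equiv), degassed MeOH, rt, argon
Reagents that add atoms: meta-chloroperoxybenzoic acid OOC(=O)c1cccc(Cl)c1
Why: Dakin-type Baeyer–Villiger oxidation of an electron-rich benzaldehyde flanked by two ortho methyl groups, in which the aryl group para to the ring oxygen migrates in preference to hydrogen, followed by methanolysis of the aryl formate.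

**Step 10**
Reactants: 18 (2R,4′R,8′R)-α-tocopherol
Product: 20 2-[(3R,7R,11R)-3-hydroxy-3,7,11,15-tetramethylhexadecyl]-3,5,6-trimethylcyclohexa-2,5-diene-1,4-dione (tocopherylquinone), via hydroxytocopherone hemiketal 19 (not isolated)
Conditions: FeCl3·6H2O (2.5 equiv), MeOH/Et2O/H2O, rt, dark
Reagents that add atoms: water O
Why: Oxidative ring opening of a 6-chromanol: two-electron oxidation by FeCl3 gives the phenoxonium ion, water adds at C8a and the hemiketal collapses to the para-quinone by breaking the O1–C8a bond, never the O1–C2 bond, so the tertiary alcohol is released with its R configuration.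

**Compound list**

1 | (2E,7R,11R)-3,7,11,15-tetramethylhexadec-2-en-1-ol (phytol) | C/C(=C\CO)CCC[C@H](C)CCC[C@H](C)CCCC(C)C | starting material
2 | [(2R,3R)-3-methyl-3-[(4R,8R)-4,8,12-trimethyltridecyl]oxiran-2-yl]methanol | OC[C@H]1O[C@]1(C)CCC[C@H](C)CCC[C@H](C)CCCC(C)C | intermediate
3 | (3R,7R,11R)-3,7,11,15-tetramethylhexadecane-1,3-diol | OCC[C@](C)(O)CCC[C@H](C)CCC[C@H](C)CCCC(C)C | intermediate
4 | ethyl (triphenylphosphoranylidene)acetate | CCOC(=O)C=P(c1ccccc1)(c1ccccc1)c1ccccc1 | starting material
5 | (3R,7R,11R)-3-hydroxy-3,7,11,15-tetramethylhexadecanal | O=CC[C@](C)(O)CCC[C@H](C)CCC[C@H](C)CCCC(C)C | intermediate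
6 | ethyl (2E,5R,9R,13R)-5-hydroxy-5,9,13,17-tetramethyloctadec-2-enoate | CCOC(=O)/C=C/C[C@](C)(O)CCC[C@H](C)CCC[C@H](C)CCCC(C)C | intermediate
7 | ethyl (5R,9R,13R)-5-hydroxy-5,9,13,17-tetramethyloctadecanoate | CCOC(=O)CCC[C@](C)(O)CCC[C@H](C)CCC[C@H](C)CCCC(C)C | intermediate
8 | (6R)-6-methyl-6-[(4R,8R)-4,8,12-trimethyltridecyl]oxan-2-one | O=C1CCC[C@@](C)(CCC[C@H](C)CCC[C@H](C)CCCC(C)C)O1 | intermediate
9 | potassium (2R)-2-methyl-2-[(4R,8R)-4,8,12-trimethyltridecyl]-3,4-dihydro-2H-pyran-6-olate | [K+].[O-]C1=CCC[C@@](C)(CCC[C@H](C)CCC[C@H](C)CCCC(C)C)O1 | intermediate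
10 | (2R)-2-methyl-2-[(4R,8R)-4,8,12-trimethyltridecyl]-3,4-dihydro-2H-pyran-6-yl diphenyl phosphate | O=P(Oc1ccccc1)(Oc1ccccc1)OC1=CCC[C@@](C)(CCC[C@H](C)CCC[C@H](C)CCCC(C)C)O1 | intermediate
11 | (Z)-but-2-en-2-ylboronic acid | C/C=C(\C)B(O)O | starting material
12 | (2R)-6-[(2E)-but-2-en-2-yl]-2-methyl-2-[(4R,8R)-4,8,12-trimethyltridecyl]-3,4-dihydro-2H-pyran | C/C=C(\C)C1=CCC[C@@](C)(CCC[C@H](C)CCC[C@H](C)CCCC(C)C)O1 | intermediate
13 | but-2-yn-1-ol | CC#CCO | starting material
14 | but-2-ynal | CC#CC=O | intermediate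
15 | (2R)-2,5,7,8-tetramethyl-2-[(4R,8R)-4,8,12-trimethyltridecyl]-3,4,4a,7-tetrahydro-2H-chromene-6-carbaldehyde (C4a–H and C7–H cis, both diene faces used) | O=CC1=C(C)C2CC[C@@](C)(CCC[C@H](C)CCC[C@H](C)CCCC(C)C)OC2=C(C)C1C | intermediate
16 | (2R)-2,5,7,8-tetramethyl-2-[(4R,8R)-4,8,12-trimethyltridecyl]-3,4-dihydro-2H-chromene-6-carbaldehyde | O=Cc1c(C)c2CC[C@@](C)(CCC[C@H](C)CCC[C@H](C)CCCC(C)C)Oc2c(C)c1C | intermediate
17 | (2R)-2,5,7,8-tetramethyl-2-[(4R,8R)-4,8,12-trimethyltridecyl]-3,4-dihydro-2H-chromen-6-yl formate | O=COc1c(C)c2CC[C@@](C)(CCC[C@H](C)CCC[C@H](C)CCCC(C)C)Oc2c(C)c1C | intermediate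
18 | (2R,4′R,8′R)-α-tocopherol | Oc1c(C)c2CC[C@@](C)(CCC[C@H](C)CCC[C@H](C)CCCC(C)C)Oc2c(C)c1C | intermediate
19 | (2R)-8a-hydroxy-2,5,7,8-tetramethyl-2-[(4R,8R)-4,8,12-trimethyltridecyl]-2,3,4,8a-tetrahydro-6H-chromen-6-one (both C8a epimers) | O=C1C(C)=C2CC[C@@](C)(CCC[C@H](C)CCC[C@H](C)CCCC(C)C)OC2(O)C(C)=C1C | intermediate
20 | 2-[(3R,7R,11R)-3-hydroxy-3,7,11,15-tetramethylhexadecyl]-3,5,6-trimethylcyclohexa-2,5-diene-1,4-dione | CC1=C(C)C(=O)C(CC[C@](C)(O)CCC[C@H](C)CCC[C@H](C)CCCC(C)C)=C(C)C1=O | target

**Step count**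

Total step count: 10.
Longest linear sequence: 9 steps (steps 1–6 and 8–10, from 1 to 20).

**Steps most likely to fail**

Step 8. The cycloaddition may be too slow, because both diene termini carry a substituent and the dienophile is β-methylated. Oligomerisation of the ynal, aldol-type attack of the enol ether on the formyl group and hydrolysis of the diene would then consume the partners. The fallback sets out from 12 and comes back at 18. Diene 12 would be heated in toluene at 60 °C with (E)-1-nitroprop-1-ene F1, freshly made by dehydrating commercial 1-nitropropan-2-ol with phthalic anhydride. This is a stronger, carbonyl-free dienophile of the same polarity and should give the 6-nitro cycloadduct F2, with the nitro group on C6 by the same regiochemical rule. A Nef reaction under basic conditions that spare the enol ether (K2CO3, aq. H2O2, MeOH) would give the ketone F3. DDQ (1.1 equiv, dioxane, rt) would dehydrogenate this mono-enol ether of a cyclohexane-1,4-dione to α-tocopherol 18. Steps 7 and 9 are then not needed.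

Step 6. Oxidative addition into the hindered, electron-rich C–O bond of the ketene acetal phosphate may be slow, so that protodeboronation of 11 and hydrolysis of 10 back to 8 win. The fallback sets out from 8 and comes back at 12. (E)-2-Bromobut-2-ene would be converted with t-BuLi (2 equiv, Et2O, −78 °C) into (Z)-but-2-en-2-yllithium F4 (retention; the descriptor changes by priority only). One addition of F4 to lactone 8 at −78 °C would give, after work-up, (2E,8R,12R,16R)-8-hydroxy-3,8,12,16,20-pentamethylhenicos-2-en-4-one F5. Cyclodehydration with catalytic pyridinium p-toluenesulfonate in benzene at reflux over 4 Å molecular sieves would close the enol ether and give diene 12. Step 5 is then not needed.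

Step 3. The tertiary β-hydroxy aldehyde 5 may lose water to the enal or undergo retro-aldol cleavage before the ylide captures it. The fallback sets out from 2 and comes back at 6. Epoxy alcohol 2 would be oxidised under Parikh–Doering conditions (SO3·pyridine, DMSO, iPr2NEt) to the epoxy aldehyde F6, which cannot eliminate. A Wittig reaction with 4 would give the (E)-γ,δ-epoxy enoate F7. Palladium-catalysed formate hydrogenolysis of this alkenyl oxirane (Pd2(dba)3·CHCl3, PBu3, HCO2H, Et3N, dioxane, rt) would cleave only the allylic C4–O bond and deliver hydride to C4, leaving the tertiary C5–O bond and its configuration intact, to give 6. Step 2 is then not needed.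

**Further compounds**

F1 | step 8 | (E)-1-nitroprop-1-ene | C/C=C/[N+](=O)[O-]
F2 | step 8 | (2R)-2,5,7,8-tetramethyl-6-nitro-2-[(4R,8R)-4,8,12-trimethyltridecyl]-3,4,4a,5,6,7-hexahydro-2H-chromene | [O-][N+](=O)C1C(C)C2CC[C@@](C)(CCC[C@H](C)CCC[C@H](C)CCCC(C)C)OC2=C(C)C1C
F3 | step 8 | (2R)-2,5,7,8-tetramethyl-2-[(4R,8R)-4,8,12-trimethyltridecyl]-3,4,4a,5-tetrahydro-2H-chromen-6(7H)-one | O=C1C(C)C2CC[C@@](C)(CCC[C@H](C)CCC[C@H](C)CCCC(C)C)OC2=C(C)C1C
F4 | step 6 | (Z)-but-2-en-2-yllithium | C/C=C(\C)[Li]
F5 | step 6 | (2E,8R,12R,16R)-8-hydroxy-3,8,12,16,20-pentamethylhenicos-2-en-4-one | C/C=C(\C)C(=O)CCC[C@](C)(O)CCC[C@H](C)CCC[C@H](C)CCCC(C)C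
F6 | step 3 | (2S,3R)-3-methyl-3-[(4R,8R)-4,8,12-trimethyltridecyl]oxirane-2-carbaldehyde | O=C[C@H]1O[C@]1(C)CCC[C@H](C)CCC[C@H](C)CCCC(C)C
F7 | step 3 | ethyl (2E)-3-[(2R,3R)-3-methyl-3-[(4R,8R)-4,8,12-trimethyltridecyl]oxiran-2-yl]prop-2-enoate | CCOC(=O)/C=C/[C@H]1O[C@]1(C)CCC[C@H](C)CCC[C@H](C)CCCC(C)C
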